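(The readings were generated by integration with made-up constants, noise included.)

The ratio of target lost to reagent lost is one once the substrate is gone, if one reagent takes one target, so time drops out of that ratio and the charge caps the loss, while how far the loss has gone by a given hour remains a matter of rate.

common to all: substrate 0.50 M; initiator 1.1 mol%

| flask | reagent | remark | time |
|---|---|---|---|
| Sunday's | 1.3 equiv | run made earlier |  |
| Saturday's | 1.8 equiv | run made earlier |  |
| epsilon | 1.10 equiv |  | 30 h |
| gamma | 3.30 equiv |  | 30 h |

- Sunday's (time / h: target / %): 1.50: 45; 3.00: 71; 6.00: 91; 12.0: 88; 20.0: 83
- Saturday's (time / h: target / %): 4.00: 91; 8.00: 80; 12.0: 73; 15.0: 67; 20.0: 62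

(standard deviation of a reading: 1.5 percentage points)

1. which of the two there is more of at the end, epsilon (target / over-reaction product)
2. which of the two there is more of at the end, gamma (target / over-reaction product)
3. target at the end, in percent of the substrate charged, epsilon
4. target at the end, in percent of the substrate charged, gamma



Two chemists read these runs differently. The first holds a clock view, a pseudo-first-order one: each flask keeps its late slope of ln(target). Sunday's readings give 0.00731 h⁻¹ and Saturday's give 0.0212 h⁻¹. Running Sunday's slope on from its last reading gives epsilon 77.1% target, and Saturday's slope gives gamma 50.1%.

The second holds a budget view. The substrate takes about one equivalent of reagent to become target, and what remains, the excess reagent, reagent equivalents minus one, is roughly what over-reaction can spend. The slopes support this: their ratio, 2.90 as read, lies near the ratio of the excesses, 2.67. For epsilon the excess is 10.0% of the substrate, so target should stay near 90.0%. For gamma the excess is 230%, which sets no ceiling, and reagent can fall no lower than about 39.4% of its charge.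

The forecast takes the budget side: 89% for epsilon, where “over-reaction is capped near” the excess, and 16% for gamma, with target ahead in epsilon and over-reaction product ahead in gamma.

The simulation gives epsilon 88.4% target and 9.82% over-reaction product, and gamma 12.1% target and 87.6% over-reaction product. The budget side wins.

    initiator → 2 initiating radical (k = 3.00 × 10⁻⁵ s⁻¹)
    substrate + initiating radical → capped initiator + first chain carrier (k = 81300 L mol⁻¹ s⁻¹)
    reagent + first chain carrier → target + second chain carrier (k = 5940 L mol⁻¹ s⁻¹)
    substrate + second chain carrier → by-product + first chain carrier (k = 1470 L mol⁻¹ s⁻¹)
    first chain carrier → ended carrier (k = 4.97 s⁻¹)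
    2 first chain carrier → ended chains (k = 6.00 × 10⁸ L mol⁻¹ s⁻¹)
    reagent + target → over-reaction product (k = 2.35 × 10⁻⁵ L mol⁻¹ s⁻¹)

Gamma's target is lost mainly to the conversion of reagent + target into over-reaction product: with that step taken away, gamma ends at 99.7% target. Epsilon's target survives in part because its reagent runs down, to 1.8% of the charge: with reagent held at its charge, epsilon ends at 26.4% target. The excess is a rough budget: epsilon's over-reaction product stands at 9.82% at the end but reaches 11.8% after 300 h, more than the excess of 10.0%. The clock keeps its ground on a flask followed over a modest stretch: Sunday's flask, carried to 30 h, gives 78.0% against the clock's 77.1%.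

Take the neighbour of epsilon charged with 4.40 equiv of reagent: its excess is 340%, so no ceiling, and reagent should bottom near 54.5% of its charge. That flask gives 3.52% target, 96.3% over-reaction product and 55% reagent.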